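The data are calculated for substances that don't exist; scatter was added.

I decided to judge the flask by the substrate left at the last reading, not by the target made, because the question was whether charging more partner would pay.

| flask | substrate | partner | free catalyst | remark |
|---|---|---|---|---|
| eta | 0.48 M | 1 equiv | 0.34 mol% | run made earlier |
| theta | 0.48 M | 1 equiv | 0.75 mol% | run made earlier |
| zeta | 0.96 M | 1 equiv | 0.5 mol% | run made earlier |
| flask | 0.48 M | 1.00 equiv | 0.5 mol% |  |

| run | time / d | target / % | substrate / % |
|---|---|---|---|
| eta | 1.04 | 11.0 | 88.7 |
| eta | 3.00 | 14.2 | 85.8 |
| eta | 5.00 | 15.2 | 85.4 |
| eta | 8.00 | 14.4 | 84.8 |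
| theta | 1.04 | 22.6 | 76.6 |
| theta | 3.00 | 28.6 | 70.6 |
| theta | 5.00 | 29.3 | 71.9 |
| theta | 8.00 | 29.1 | 71.1 |
| zeta | 1.04 | 30.4 | 70.2 |
| zeta | 3.00 | 37.5 | 63.7 |
| zeta | 5.00 | 36.5 | 62.7 |
| zeta | 8.00 | 38.5 | 62.3 |

(readings scatter by 0.5 percentage points)

- a species is counted by the substrate in it: one self-condensation product counts as two
- the earlier runs were read with a standard deviation of 0.5 percentage points
- candidate steps: substrate + free catalyst <-> catalyst intermediate A; partner + catalyst intermediate A -> catalyst intermediate B; catalyst intermediate B -> free catalyst + target; 2 substrate -> self-condensation product; free catalyst -> spent catalyst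

- apparent order in partner when 5.0 % of the substrate are converted (percent change of the rate of making target for one percent more partner charged)
- factor on the rate of making target when 5.0 % of the substrate are converted if partner is charged twice over

In the eta run target read 14.2 % at 3.00 d and 14.4 % at 8.00 d, so within the scatter target had stopped rising with substrate still there. I therefore took the negative logarithm of the fraction of substrate left at the last reading and divided it by the catalyst loading. Eta gave 48.5 and theta 45.5, so their mean, 47.0, was my life number, the work a charge of catalyst does per unit of loading. For the flask it promised 79.1 % of the substrate left.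

The zeta run, with twice the substrate and partner per litre, gave 94.6. If the life number grows with substrate to the first power and with partner to some order, a first-order partner would multiply it by 4. My bound from above began at an order of 1, and my bound from below stayed at 0, since partner enters as a reagent. Setting the zeta value against theta, the lower of the two at the lower strength, brought my upper figure down to 0.0573, a factor of about 1.04 for double partner. That figure was an estimate read from scattered readings over whole runs, not a measurement at the asked conversion. The forecast, 0.03 and 1.02, argued that “Capture of substrate is therefore rate-limiting”, and it stood inside my bracket.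

The flask gave an order of 0.11 and a factor of 1.05, both above my bracket.

substrate + free catalyst ⇌ catalyst intermediate A (K = 1.91 L mol⁻¹, k = 5.94 L mol⁻¹ h⁻¹); partner + catalyst intermediate A → catalyst intermediate B (k = 132 L mol⁻¹ h⁻¹); catalyst intermediate B → free catalyst + target (k = 626 h⁻¹); 2 substrate → self-condensation product (k = 2.83 × 10⁻⁵ L mol⁻¹ h⁻¹); free catalyst → spent catalyst (k = 0.0592 h⁻¹) Its substrate left at 8.00 d was 79 %, a life number of 46.5. Without the conversion of free catalyst into spent catalyst, the flask's rate at the asked conversion stood at 1.29 times the actual one, and its apparent order in free catalyst fell from 1.3 to 1.0. So in this flask, arriving sooner meant meeting more living catalyst. The flask reached that conversion at 0.186 d, and twice the partner multiplied this time by 0.953.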